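## Retrosynthetic overview

1. The target is (2R,3R)-3,5-dihydroxy-7-methoxy-8-(3-methylbut-2-enyl)flavanone; its 5-OH and 3-OH are unmasked last, from a 5-methyl ether and a 3-MOM ether.
2. The plan rests on one feature: ring C is fused to ring A at the neighbouring carbons C4a and C8a and is held there by only two bonds, C8a–O1 and C4a–C4. Cutting both turns ring A into an aryne (C4a≡C8a) and ring C into an open-chain anti β-hydroxy ester that already carries C2 and C3.
3. Aryne precursor: an ortho-silyl aryl triflate from 3,5-dimethoxyphenol by two carbamate-directed ortho-metalations (silylation at the future C4a, then copper-mediated prenylation at the future C8) and carbamate-to-triflate exchange.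
4. Hydroxy ester: methyl (2R,3S)-3-phenylglycidate, benzylic opening with benzyl alcohol (inversion at the benzylic carbon), MOM on the α-oxygen, hydrogenolysis.
5. Ring order: rings A and B are bought intact; ring C is the only ring made, in the aryne annulation.

Key step: step 8

Remark on the chemistry: flavanone numbering (O1, C2, C3, C4, C4a, C5 to C8, C8a) is used for the target and for the ring A carbons of every precursor. The benzylic oxygen is carried as a benzyl ether, because benzyl alcohol tolerates the Lewis acid of the epoxide opening.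

## Route

Step 1
Reactants: 1 3,5-dimethoxyphenol
Product: 2 3,5-dimethoxyphenyl N-isopropylcarbamate
Conditions: i-PrNCO, Et3N (cat.), CH2Cl2, rt
Reagents that add atoms: isopropyl isocyanate CC(C)N=C=O
Why: Base-catalysed addition of the phenol to the isocyanate (carbamoylation) installs a strong ortho-directing group that can later be removed by E1cB loss of the isocyanate.

Step 2
Reactants: 2 3,5-dimethoxyphenyl N-isopropylcarbamate
Product: 6 3,5-dimethoxy-2-(trimethylsilyl)phenyl N-isopropylcarbamate, via N-silyl carbamate 3 (not isolated), via ortho-lithio N-silyl carbamate 4 (not isolated), via N,C-disilyl carbamate 5 (not isolated)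
Conditions: TMSOTf, TMEDA, Et2O, 0 °C to rt; n-BuLi (2 equiv), TMEDA, −78 °C; TMSCl, −78 °C to rt; aq. NH4Cl
Reagents that add atoms: chlorotrimethylsilane C[Si](C)(C)Cl
Why: Directed ortho-metalation: after in situ N-silylation the carbamate should steer n-BuLi to the position between itself and a methoxyl (the future C4a), which both groups activate, and the aryllithium is trapped by TMSCl; the N–Si bond falls off on mild aqueous work-up.

Step 3
Reactants: 6 3,5-dimethoxy-2-(trimethylsilyl)phenyl N-isopropylcarbamate; 7 1-bromo-3-methylbut-2-ene (prenyl bromide)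
Product: 12 3,5-dimethoxy-2-(3-methylbut-2-enyl)-6-(trimethylsilyl)phenyl N-isopropylcarbamate, via N-triethylsilyl carbamate 8 (not isolated), via aryllithium 9 (not isolated), via arylcopper 10 (not isolated), via N-triethylsilyl prenyl carbamate 11 (not isolated)
Conditions: TESOTf, TMEDA, Et2O, 0 °C to rt; n-BuLi (2 equiv), TMEDA, −78 °C; CuBr·SMe2, THF, −78 to −40 °C; 7, −40 to 0 °C; aq. NH4Cl/NH3, rt
Reagents that add atoms: none
Why: A second directed ortho-metalation, run after in situ N-protection with the somewhat sturdier triethylsilyl group because the N–Si bond now has to last through transmetalation and warming to 0 °C, can only use the remaining position beside the carbamate (the future C8), and the arylcopper should couple with the primary allylic bromide at its CH2 terminus (copper-mediated allylic substitution) to give the linear prenyl group; the N–Si bond is hydrolysed in the ammoniacal work-up, and placing silicon on the ring first avoids lateral deprotonation of a benzylic, allylic CH2.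

Step 4
Reactants: 12 3,5-dimethoxy-2-(3-methylbut-2-enyl)-6-(trimethylsilyl)phenyl N-isopropylcarbamate
Product: 14 3,5-dimethoxy-2-(3-methylbut-2-enyl)-6-(trimethylsilyl)phenyl trifluoromethanesulfonate, via 2-prenyl-6-silyl phenol 13 (not isolated)
Conditions: DBU, Et2NH, MeCN, 40 °C; then PhNTf2, rt to 40 °C
Reagents that add atoms: N-phenylbis(trifluoromethanesulfonimide) O=S(=O)(N(c1ccccc1)S(=O)(=O)C(F)(F)F)C(F)(F)F
Why: DBU removes the carbamate N–H and the anion expels the phenoxide (E1cB, the isocyanate being caught by Et2NH); the phenoxide is then triflated in the same pot by PhNTf2 (sulfonyl transfer), a mild reagent that leaves the alkene and the aryl silane alone.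

Step 5
Reactants: 15 methyl (2R,3S)-3-phenylglycidate; 16 benzyl alcohol
Product: 17 methyl (2R,3R)-3-(benzyloxy)-2-hydroxy-3-phenylpropanoate
Conditions: 16 (3 equiv), BF3·OEt2 (cat.), CH2Cl2, −20 to 0 °C
Reagents that add atoms: none
Why: Lewis-acid-catalysed alcoholysis of an aryl glycidate: BF3 weakens the benzylic C3–O bond, the ester deactivates C2, and backside attack of benzyl alcohol at C3 inverts it (S to R) while C2 keeps its configuration, which sets the anti (2R,3R) relationship.

Step 6
Reactants: 17 methyl (2R,3R)-3-(benzyloxy)-2-hydroxy-3-phenylpropanoate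
Product: 18 methyl (2R,3R)-3-(benzyloxy)-2-(methoxymethoxy)-3-phenylpropanoate
Conditions: MOMCl, i-Pr2NEt, n-Bu4NI (cat.), CH2Cl2, 0 to 40 °C
Reagents that add atoms: chloromethyl methyl ether COCCl
Why: O-alkylation of the α-hydroxyl with the chloromethyl ether (MOM protection) under a hindered amine base, which is too weak to epimerise C2.

Step 7
Reactants: 18 methyl (2R,3R)-3-(benzyloxy)-2-(methoxymethoxy)-3-phenylpropanoate
Product: 19 methyl (2R,3R)-3-hydroxy-2-(methoxymethoxy)-3-phenylpropanoate
Conditions: H2 (1 atm), 10% Pd/C, EtOAc, rt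
Reagents that add atoms: none
Why: Catalytic hydrogenolysis should cleave the unhindered PhCH2–O bond, whereas the C3–O bond, secondary and deactivated by the neighbouring α-alkoxy ester, should persist; the MOM acetal and the ester are inert.

Step 8
Reactants: 19 methyl (2R,3R)-3-hydroxy-2-(methoxymethoxy)-3-phenylpropanoate; 14 3,5-dimethoxy-2-(3-methylbut-2-enyl)-6-(trimethylsilyl)phenyl trifluoromethanesulfonate
Product: 23 (2R,3R)-5,7-dimethoxy-3-(methoxymethoxy)-8-(3-methylbut-2-enyl)flavanone, via potassium alkoxide 20 (not isolated), via aryne 21 (not isolated), via aryl anion 22 (not isolated)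
Conditions: KN(SiMe3)2 (1.0 equiv), THF, −78 °C; 14 (1.5 equiv), CsF, 18-crown-6, THF, −78 °C to rt; pH 7 buffer at 0 °C
Reagents that add atoms: none
Why: Proposed new method: fluoride strips the silyl group from 14 and triflate leaves to give aryne 21, alkoxide 20 adds to C8a so that the charge ends at C4a next to the C5 methoxyl, and aryl anion 22 then adds to the ester carbonyl and expels methoxide, which forms C8a–O1 and C4–C4a in one operation. The closest known reaction type is the aryne annulation of salicylate esters to xanthones (phenoxide addition followed by acyl substitution by the aryl anion), extended here from a phenoxide to an aliphatic β-alkoxide. Ring C closes by a 6-exo-trig acyl substitution. No stereocentre is made: the C2–O1 bond is the old carbinol C–O bond and is never broken, and C3 is not touched, so the anti ester maps onto the trans (2R,3R) ring with retention at both centres, and since trans is the more stable diequatorial arrangement, enolisation at C3 alone would not erode it. The step needs addition at C8a rather than C4a, which the inductive and distortion effect of the C5 methoxyl should secure because each aryne carbon carries one ortho substituent and sterics therefore do not decide, and it needs acylation to outrun protonation of 22, which the aprotic THF medium (no acetonitrile) and the six-membered reach of the ester favour. The excess of 14 consumes the methoxide set free (attack at silicon), which should shield the product from base-induced opening of ring C, and the low temperature holds back retro-aldol cleavage of 20.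

Step 9
Reactants: 23 (2R,3R)-5,7-dimethoxy-3-(methoxymethoxy)-8-(3-methylbut-2-enyl)flavanone
Product: 24 (2R,3R)-3-hydroxy-5,7-dimethoxy-8-(3-methylbut-2-enyl)flavanone
Conditions: HCl (aq., 3 M)/MeOH, 45 °C
Reagents that add atoms: none
Why: Acid-catalysed methanolysis of the MOM acetal; there is no base present to open ring C, and the prenyl group has no free ortho hydroxyl to cyclise onto (C7 is a methyl ether, C8a carries the ring oxygen).

Step 10
Reactants: 24 (2R,3R)-3-hydroxy-5,7-dimethoxy-8-(3-methylbut-2-enyl)flavanone
Product: 25 (2R,3R)-3,5-dihydroxy-7-methoxy-8-(3-methylbut-2-enyl)flavanone (target)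
Conditions: MgI2·OEt2 (excess), THF, 50 °C; aq. NH4Cl
Reagents that add atoms: none
Why: Chelation-controlled ether cleavage: magnesium bridges C4=O and the peri 5-methoxyl, so iodide should remove only that methyl group by SN2, while the 7-methoxyl cannot chelate and the aprotic medium spares the prenyl double bond.

## Compound list

1 | 3,5-dimethoxyphenol | COc1cc(O)cc(OC)c1 | starting material
2 | 3,5-dimethoxyphenyl N-isopropylcarbamate | COc1cc(OC)cc(OC(=O)NC(C)C)c1 | intermediate
3 | 3,5-dimethoxyphenyl N-isopropyl-N-(trimethylsilyl)carbamate | COc1cc(OC)cc(OC(=O)N(C(C)C)[Si](C)(C)C)c1 | intermediate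
4 | 2-lithio-3,5-dimethoxyphenyl N-isopropyl-N-(trimethylsilyl)carbamate | COc1cc(OC)c([Li])c(OC(=O)N(C(C)C)[Si](C)(C)C)c1 | intermediate
5 | 3,5-dimethoxy-2-(trimethylsilyl)phenyl N-isopropyl-N-(trimethylsilyl)carbamate | COc1cc(OC)c([Si](C)(C)C)c(OC(=O)N(C(C)C)[Si](C)(C)C)c1 | intermediate
6 | 3,5-dimethoxy-2-(trimethylsilyl)phenyl N-isopropylcarbamate | COc1cc(OC)c([Si](C)(C)C)c(OC(=O)NC(C)C)c1 | intermediate
7 | 1-bromo-3-methylbut-2-ene (prenyl bromide) | CC(C)=CCBr | starting material
8 | 3,5-dimethoxy-2-(trimethylsilyl)phenyl N-isopropyl-N-(triethylsilyl)carbamate | COc1cc(OC)c([Si](C)(C)C)c(OC(=O)N(C(C)C)[Si](CC)(CC)CC)c1 | intermediate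
9 | 6-lithio-3,5-dimethoxy-2-(trimethylsilyl)phenyl N-isopropyl-N-(triethylsilyl)carbamate | COc1cc(OC)c([Si](C)(C)C)c(OC(=O)N(C(C)C)[Si](CC)(CC)CC)c1[Li] | intermediate
10 | 6-cuprio-3,5-dimethoxy-2-(trimethylsilyl)phenyl N-isopropyl-N-(triethylsilyl)carbamate | COc1cc(OC)c([Si](C)(C)C)c(OC(=O)N(C(C)C)[Si](CC)(CC)CC)c1[Cu] | intermediate
11 | 3,5-dimethoxy-2-(3-methylbut-2-enyl)-6-(trimethylsilyl)phenyl N-isopropyl-N-(triethylsilyl)carbamate | COc1cc(OC)c([Si](C)(C)C)c(OC(=O)N(C(C)C)[Si](CC)(CC)CC)c1CC=C(C)C | intermediate
12 | 3,5-dimethoxy-2-(3-methylbut-2-enyl)-6-(trimethylsilyl)phenyl N-isopropylcarbamate | COc1cc(OC)c([Si](C)(C)C)c(OC(=O)NC(C)C)c1CC=C(C)C | intermediate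
13 | 3,5-dimethoxy-2-(3-methylbut-2-enyl)-6-(trimethylsilyl)phenol | COc1cc(OC)c([Si](C)(C)C)c(O)c1CC=C(C)C | intermediate
14 | 3,5-dimethoxy-2-(3-methylbut-2-enyl)-6-(trimethylsilyl)phenyl trifluoromethanesulfonate | COc1cc(OC)c([Si](C)(C)C)c(OS(=O)(=O)C(F)(F)F)c1CC=C(C)C | intermediate
15 | methyl (2R,3S)-3-phenylglycidate | COC(=O)[C@@H]1O[C@H]1c1ccccc1 | starting material
16 | benzyl alcohol | OCc1ccccc1 | starting material
17 | methyl (2R,3R)-3-(benzyloxy)-2-hydroxy-3-phenylpropanoate | c1ccccc1CO[C@H](c1ccccc1)[C@@H](O)C(=O)OC | intermediate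
18 | methyl (2R,3R)-3-(benzyloxy)-2-(methoxymethoxy)-3-phenylpropanoate | c1ccccc1CO[C@H](c1ccccc1)[C@@H](OCOC)C(=O)OC | intermediate
19 | methyl (2R,3R)-3-hydroxy-2-(methoxymethoxy)-3-phenylpropanoate | O[C@H](c1ccccc1)[C@@H](OCOC)C(=O)OC | intermediate
20 | potassium alkoxide of 19 | [K+].[O-][C@H](c1ccccc1)[C@@H](OCOC)C(=O)OC | intermediate
21 | 3,5-dimethoxy-6-(3-methylbut-2-enyl)benzyne (triple bond C4a≡C8a) | COC1=C(CC=C(C)C)C#CC(OC)=C1 | intermediate
22 | potassium aryl anion at C4a of the C8a–O aryl ether | [K+].COc1cc(OC)[c-]c(O[C@H](c2ccccc2)[C@@H](OCOC)C(=O)OC)c1CC=C(C)C | intermediate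
23 | (2R,3R)-5,7-dimethoxy-3-(methoxymethoxy)-8-(3-methylbut-2-enyl)flavanone | COc1cc(OC)c2c(c1CC=C(C)C)O[C@H](c1ccccc1)[C@@H](OCOC)C2=O | intermediate
24 | (2R,3R)-3-hydroxy-5,7-dimethoxy-8-(3-methylbut-2-enyl)flavanone | COc1cc(OC)c2c(c1CC=C(C)C)O[C@H](c1ccccc1)[C@@H](O)C2=O | intermediate
25 | (2R,3R)-3,5-dihydroxy-7-methoxy-8-(3-methylbut-2-enyl)flavanone | COc1cc(O)c2c(c1CC=C(C)C)O[C@H](c1ccccc1)[C@@H](O)C2=O | target

## Count and risks

Total step count: 10.
Longest linear sequence: 7 steps (steps 1, 2, 3, 4, 8, 9, 10 from 3,5-dimethoxyphenol); the ester branch (steps 5, 6, 7) joins at step 8.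

Steps most likely to fail:

1. Step 8 (Proposed new method).
   - What may go wrong: the alkoxide may fragment by retro-aldol cleavage, or attack silicon or sulfur of 14, before it adds to the aryne. Addition may partly occur at C4a. The aryl anion may be protonated, or may abstract the ester α-proton with β-elimination of the aryloxide, faster than it acylates. The methoxide released may open ring C of the product and erase C2.
   - Fallback (known chemistry), setting out from 14 and coming back at 24: 14 is treated with CsF and acetic acid in THF at 125 °C in a sealed tube. Acetate adds to the aryne at C8a and the aryl anion takes over the acetyl group (carboxylic acid C–O insertion), which should give 1-[2-hydroxy-4,6-dimethoxy-3-(3-methylbut-2-enyl)phenyl]ethanone F1. Claisen–Schmidt condensation with benzaldehyde (KOH, EtOH, rt) should give (E)-2'-hydroxy-4',6'-dimethoxy-3'-(3-methylbut-2-enyl)chalcone F2, and MOMCl with NaH in DMF its 2'-O-methoxymethyl ether F3. Juliá–Colonna epoxidation (poly-L-leucine, urea–H2O2, DBU, THF) attacks only the electron-poor enone double bond and should give [2-(methoxymethoxy)-4,6-dimethoxy-3-(3-methylbut-2-enyl)phenyl][(2R,3S)-3-phenyloxiran-2-yl]methanone F4. HCl in MeOH at 50 °C then frees the phenol, which opens the epoxide at the benzylic carbon (6-endo, inversion) to give trans-configured 24; step 10 completes the route.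

2. Step 3.
   - What may go wrong: metalation between the two methoxyls instead of beside the carbamate, carbamoyl migration to carbon on warming before the copper reagent has coupled, or coupling at the tertiary terminus of the allyl unit to give the branched isomer.
   - Fallback, setting out from 6 and coming back at 13: the carbamate of 6 is removed with DBU and Et2NH in MeCN to give 3,5-dimethoxy-2-(trimethylsilyl)phenol F5. O-Allylation with allyl bromide and K2CO3 in acetone gives allyl 3,5-dimethoxy-2-(trimethylsilyl)phenyl ether F6. Claisen rearrangement in N,N-diethylaniline at 190 °C moves the allyl group to the only free ortho position and gives 2-allyl-3,5-dimethoxy-6-(trimethylsilyl)phenol F7. Cross-metathesis with 2-methylbut-2-ene and the second-generation Grubbs catalyst RuCl2(=CHPh)(PCy3)(H2IMes) in CH2Cl2 at 40 °C gives phenol 13, which is triflated with PhNTf2 and DBU as in the second stage of step 4 to give 14.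

3. Step 2.
   - What may go wrong: deprotonation between the two methoxyls instead of beside the carbamate, anionic Fries shift of the carbamoyl group before silylation, or loss of silicon from the very electron-rich aryl silane by ipso-protonation on work-up.
   - Fallback, setting out from 1 and coming back at 6: bromination of 1 with NBS in CH2Cl2 at −78 °C gives 2-bromo-3,5-dimethoxyphenol F8, separated from its para isomer. Heating with HN(SiMe3)2 in THF gives (2-bromo-3,5-dimethoxyphenoxy)trimethylsilane F9. n-BuLi in THF at −78 °C effects bromine–lithium exchange and O-to-C silyl shift (retro-Brook rearrangement) to give 3,5-dimethoxy-2-(trimethylsilyl)phenol F5, the compound also named in the fallback for step 3. Carbamoylation with i-PrNCO and Et3N as in step 1 gives 6.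

## Further compounds

F1 | step 8 | 1-[2-hydroxy-4,6-dimethoxy-3-(3-methylbut-2-enyl)phenyl]ethanone | CC(=O)c1c(O)c(CC=C(C)C)c(OC)cc1OC
F2 | step 8 | (E)-2'-hydroxy-4',6'-dimethoxy-3'-(3-methylbut-2-enyl)chalcone | O=C(/C=C/c1ccccc1)c1c(O)c(CC=C(C)C)c(OC)cc1OC
F3 | step 8 | (E)-4',6'-dimethoxy-2'-(methoxymethoxy)-3'-(3-methylbut-2-enyl)chalcone | O=C(/C=C/c1ccccc1)c1c(OCOC)c(CC=C(C)C)c(OC)cc1OC
F4 | step 8 | [2-(methoxymethoxy)-4,6-dimethoxy-3-(3-methylbut-2-enyl)phenyl][(2R,3S)-3-phenyloxiran-2-yl]methanone | O=C(c1c(OCOC)c(CC=C(C)C)c(OC)cc1OC)[C@@H]1O[C@H]1c1ccccc1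
F5 | step 3 | 3,5-dimethoxy-2-(trimethylsilyl)phenol | COc1cc(O)c([Si](C)(C)C)c(OC)c1
F6 | step 3 | allyl 3,5-dimethoxy-2-(trimethylsilyl)phenyl ether | C=CCOc1cc(OC)cc(OC)c1[Si](C)(C)C
F7 | step 3 | 2-allyl-3,5-dimethoxy-6-(trimethylsilyl)phenol | C=CCc1c(O)c([Si](C)(C)C)c(OC)cc1OC
F8 | step 2 | 2-bromo-3,5-dimethoxyphenol | COc1cc(O)c(Br)c(OC)c1
F9 | step 2 | (2-bromo-3,5-dimethoxyphenoxy)trimethylsilane | COc1cc(O[Si](C)(C)C)c(Br)c(OC)c1
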